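**Assumption:** (R)-4-hydroxycyclopent-2-enone, (S)-3-methylpentanoic acid, (R)-2-methylbutanoic acid and methyl diazoacetate (as a CH2Cl2 solution) are taken as catalogue compounds.

**Retrosynthetic overview**
1. Target ⇐ C2–OTf replaced by C2–H (Pd/hydride) ⇐ enol triflate of a 2-oxocyclohexane-1-carboxylate that already carries all three esters.
2. That β-keto ester ⇐ one-carbon ring expansion (1,2-shift of the ring CH2) of a 2,3,4-tris(acyloxy)cyclopentanone with methyl diazoacetate; C1 and CO2Me arrive together.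
3. Tris(acyloxy)cyclopentanone ⇐ stepwise O-acylation of a cis-2,3-diol (acetyl on the α-ketol OH, then (R)-2-methylbutanoyl).
4. Diol ⇐ anti-selective OsO4 dihydroxylation of the (S)-3-methylpentanoate of (R)-4-hydroxycyclopent-2-enone.
5. Rings: the carbocycle is bought five-membered and becomes the cyclohexene in the ring-expansion step; no other ring is formed.

**Route**

Step 1
Reactants: 1 (R)-4-hydroxycyclopent-2-en-1-one; 2 (S)-3-methylpentanoic acid
Product: 3 (1R)-4-oxocyclopent-2-en-1-yl (3S)-3-methylpentanoate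
Conditions: DCC (1.15 eq), DMAP (5 mol%), CH2Cl2, 0 °C → rt
Reagents that add atoms: none
Why: Steglich esterification acylates the secondary allylic OH without touching either stereocentre, and cold, low-DMAP conditions keep the γ-acyloxy enone from eliminating.

Step 2
Reactants: 3 (1R)-4-oxocyclopent-2-en-1-yl (3S)-3-methylpentanoate
Product: 4 (2S,3R,4R)-2,3-dihydroxy-4-[(3S)-3-methylpentanoyloxy]cyclopentan-1-one (2,3-cis-diol, trans to the ester)
Conditions: K2OsO2(OH)4 (1 mol%), NMO (1.2 eq), citric acid (0.75 eq), t-BuOH/H2O 1:1, rt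
Reagents that add atoms: N-methylmorpholine N-oxide, C[N+]1([O-])CCOCC1; water, O
Why: Upjohn-type OsO4 syn-dihydroxylation in citric-acid-buffered medium is fast for electron-poor enones and non-basic (no β-elimination or ketol isomerisation), and osmium adds to the face anti to the C4 acyloxy group, which sets C2 and C3.

Step 3
Reactants: 4 (2S,3R,4R)-2,3-dihydroxy-4-[(3S)-3-methylpentanoyloxy]cyclopentan-1-one
Product: 5 (2S,3S,4R)-2-acetoxy-3-hydroxy-4-[(3S)-3-methylpentanoyloxy]cyclopentan-1-one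
Conditions: Ac2O (1.05 eq), pyridine (3 eq), CH2Cl2, −20 → 0 °C
Reagents that add atoms: acetic anhydride, CC(=O)OC(C)=O
Why: Kinetic site-selective acylation is expected at the α-ketol OH on C2, which is the more acidic and less hindered hydroxyl (C3–OH sits between two oxygenated sp3 carbons), and low temperature suppresses 2→3 acetyl migration and E1cB loss of the C4 ester.

Step 4
Reactants: 5 (2S,3S,4R)-2-acetoxy-3-hydroxy-4-[(3S)-3-methylpentanoyloxy]cyclopentan-1-one; 6 (R)-2-methylbutanoic acid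
Product: 7 (2S,3S,4R)-2-acetoxy-3-[(2R)-2-methylbutanoyloxy]-4-[(3S)-3-methylpentanoyloxy]cyclopentan-1-one
Conditions: 6 (1.5 eq), DCC (1.6 eq), DMAP (0.2 eq), CH2Cl2, 0 °C → rt
Reagents that add atoms: none
Why: Steglich esterification of the remaining hindered secondary alcohol; the α-stereocentre of the aliphatic acid does not racemise under carbodiimide/catalytic DMAP at 0 °C and no ring stereocentre is touched.

Step 5
Reactants: 7 (2S,3S,4R)-2-acetoxy-3-[(2R)-2-methylbutanoyloxy]-4-[(3S)-3-methylpentanoyloxy]cyclopentan-1-one; 8 methyl diazoacetate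
Product: 10 methyl (3S,4S,5R)-3-acetoxy-4-[(2R)-2-methylbutanoyloxy]-5-[(3S)-3-methylpentanoyloxy]-2-(trifluoromethylsulfonyloxy)cyclohex-1-ene-1-carboxylate, via ring-expanded β-keto ester 9 (not isolated)
Conditions: Sc(OTf)3 (10 mol%), 8 (1.3 eq, slow addition), CH2Cl2, −20 → 0 °C; then i-Pr2NEt (2.5 eq), Tf2O (1.3 eq), −78 °C
Reagents that add atoms: triflic anhydride, O=S(=O)(OS(=O)(=O)C(F)(F)F)C(F)(F)F
Why: Proposed new method: Sc(OTf)3-catalysed C-insertion of unsubstituted methyl diazoacetate into an α,β,β′-tris(acyloxy)cyclopentanone with a site-selective 1,2-shift – Sc(III) chelates the ketone and the α-acetoxy group, the diazo carbon adds to the activated C=O, and in the β-oxido diazonium the electron-richer C5 methylene migrates antiperiplanar to N2 while the acetoxy-bearing C2 (migratory aptitude lowered by the σ-withdrawing ester oxygen) stays, so CH(CO2Me) is inserted between C=O and CH2 with no stereocentre touched, and the enolised β-keto ester is then O-triflated in the same flask by standard Tf2O/amine enol triflation; the closest known reaction type is the Lewis-acid-promoted Büchner–Curtius–Schlotterbeck (Tiffeneau–Demjanov-type) diazoacetate ring expansion of simple cycloalkanones and the Sc-catalysed diazo ester homologation of α-keto esters, neither shown on α-acyloxy ketones that carry β-leaving groups.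

Step 6
Reactants: 10 methyl (3S,4S,5R)-3-acetoxy-4-[(2R)-2-methylbutanoyloxy]-5-[(3S)-3-methylpentanoyloxy]-2-(trifluoromethylsulfonyloxy)cyclohex-1-ene-1-carboxylate
Product: 11 methyl (3R,4S,5R)-3-acetoxy-4-[(2R)-2-methylbutanoyloxy]-5-[(3S)-3-methylpentanoyloxy]cyclohex-1-ene-1-carboxylate (CNP0188172.1)
Conditions: Pd(PPh3)4 (5 mol%), Bu3SnH (1.05 eq, slow addition), LiCl (3 eq), THF, 0 °C → rt
Reagents that add atoms: none
Why: Pd(0)-catalysed hydrogenolysis of an enol triflate with tin hydride (Stille-type triflate reduction) should work because oxidative addition into the electron-poor vinyl C–OTf bond is much faster than ionisation of the secondary allylic acetate and the hydride is kept limiting; no stereocentre changes.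

**Compound list**
1 | (R)-4-hydroxycyclopent-2-en-1-one | O[C@@H]1CC(=O)C=C1 | starting material
2 | (S)-3-methylpentanoic acid | CC[C@H](C)CC(=O)O | starting material
3 | (1R)-4-oxocyclopent-2-en-1-yl (3S)-3-methylpentanoate | CC[C@H](C)CC(=O)O[C@@H]1CC(=O)C=C1 | intermediate
4 | (2S,3R,4R)-2,3-dihydroxy-4-[(3S)-3-methylpentanoyloxy]cyclopentan-1-one | CC[C@H](C)CC(=O)O[C@@H]1CC(=O)[C@@H](O)[C@H]1O | intermediate
5 | (2S,3S,4R)-2-acetoxy-3-hydroxy-4-[(3S)-3-methylpentanoyloxy]cyclopentan-1-one | CC[C@H](C)CC(=O)O[C@@H]1CC(=O)[C@@H](OC(C)=O)[C@H]1O | intermediate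
6 | (R)-2-methylbutanoic acid | CC[C@@H](C)C(=O)O | starting material
7 | (2S,3S,4R)-2-acetoxy-3-[(2R)-2-methylbutanoyloxy]-4-[(3S)-3-methylpentanoyloxy]cyclopentan-1-one | CC[C@H](C)CC(=O)O[C@@H]1CC(=O)[C@@H](OC(C)=O)[C@H]1OC(=O)[C@H](C)CC | intermediate
8 | methyl diazoacetate | COC(=O)C=[N+]=[N-] | starting material
9 | methyl (3S,4S,5R)-3-acetoxy-4-[(2R)-2-methylbutanoyloxy]-5-[(3S)-3-methylpentanoyloxy]-2-oxocyclohexane-1-carboxylate (C1 epimers/enol tautomer) | CC[C@H](C)CC(=O)O[C@@H]1CC(C(=O)OC)C(=O)[C@@H](OC(C)=O)[C@H]1OC(=O)[C@H](C)CC | intermediate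
10 | methyl (3S,4S,5R)-3-acetoxy-4-[(2R)-2-methylbutanoyloxy]-5-[(3S)-3-methylpentanoyloxy]-2-(trifluoromethylsulfonyloxy)cyclohex-1-ene-1-carboxylate | CC[C@H](C)CC(=O)O[C@@H]1CC(C(=O)OC)=C(OS(=O)(=O)C(F)(F)F)[C@@H](OC(C)=O)[C@H]1OC(=O)[C@H](C)CC | intermediate
11 | methyl (3R,4S,5R)-3-acetoxy-4-[(2R)-2-methylbutanoyloxy]-5-[(3S)-3-methylpentanoyloxy]cyclohex-1-ene-1-carboxylate | CC[C@H](C)CC(=O)O[C@@H]1CC(C(=O)OC)=C[C@@H](OC(C)=O)[C@H]1OC(=O)[C@H](C)CC | target

**Totals**
Total step count: 6. Longest linear sequence: 6 (1 → 3 → 4 → 5 → 7 → 10 → 11).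

**Three steps most likely to fail**

Step 3 (site-selective acetylation of the cis-diol; 5 can also suffer 2→3 acetyl migration before step 4). The fallback sets out from 4 and comes back to the route at 11. It postpones the diol differentiation to the cyclohexene. Diol 4 is protected (2,2-dimethoxypropane, PPTS) as the cis-fused acetonide F1. F1 is carried through the diazoacetate insertion/triflation of step 5, via the β-keto ester F2, to the enol triflate F3. Pd/Bu3SnH reduction as in step 6 gives methyl 3,4-O-isopropylidene-5-O-[(3S)-3-methylpentanoyl]shikimate F4. Aqueous TFA frees methyl 5-O-[(3S)-3-methylpentanoyl]shikimate F5. MeC(OMe)3 with catalytic CSA closes the 3,4-cyclic methyl orthoacetate F6. Mild hydrolysis of F6 (80% AcOH) opens it to the pseudo-axial ester, the 3-O-acetate F7; this follows the axial-ester rule for cis-diol orthoesters and does not depend on kinetic acylation selectivity. Steglich esterification of the free 4-OH with 6 then gives 11.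

Step 5 (the proposed ring expansion: migration regiochemistry, epoxide formation or Lewis-acid-induced loss of a β-acyloxy group). The fallback sets out from 7 and comes back at 9, using two known reactions. Methyl lithiodiazoacetate (8, LDA, THF, −78 °C, AcOH quench at −78 °C) adds to the ketone in an aldol-type step to give the β-hydroxy-α-diazo ester F8. Rh2(OAc)4 (1 mol%, CH2Cl2, rt) then converts F8, through the rhodium carbenoid and 1,2-alkyl shift, into 9, which is triflated as before.

Step 6 (Pd may ionise the allylic 3-acetate, or excess hydride may over-reduce). The fallback sets out from 9, worked up instead of being triflated, and comes back at 11 without palladium. NaBH4 (MeOH/THF, −40 °C) reduces the ketone to the β-hydroxy ester F9. MsCl/Et3N gives the mesylate F10. DBU (0 °C) then effects E1cB elimination towards C1 to give 11.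

**Further compounds**
F1 | step 3 | 2,3-O-isopropylidene acetal of 4 (cis-fused, configuration unchanged) | CC[C@H](C)CC(=O)O[C@@H]1CC(=O)[C@H]2OC(C)(C)O[C@@H]12
F2 | step 3 | methyl 3,4-O-isopropylidene-5-[(3S)-3-methylpentanoyloxy]-2-oxocyclohexane-1-carboxylate (ring configuration as in 9, C1 epimers/enol) | CC[C@H](C)CC(=O)O[C@@H]1CC(C(=O)OC)C(=O)[C@H]2OC(C)(C)O[C@@H]12
F3 | step 3 | enol triflate of F2 (2-triflyloxycyclohex-1-ene-1-carboxylate) | CC[C@H](C)CC(=O)O[C@@H]1CC(C(=O)OC)=C(OS(=O)(=O)C(F)(F)F)[C@H]2OC(C)(C)O[C@@H]12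
F4 | step 3 | methyl 3,4-O-isopropylidene-5-O-[(3S)-3-methylpentanoyl]shikimate | CC[C@H](C)CC(=O)O[C@@H]1CC(C(=O)OC)=C[C@H]2OC(C)(C)O[C@@H]12
F5 | step 3 | methyl 5-O-[(3S)-3-methylpentanoyl]shikimate | CC[C@H](C)CC(=O)O[C@@H]1CC(C(=O)OC)=C[C@@H](O)[C@H]1O
F6 | step 3 | 3,4-cyclic methyl orthoacetate of F5 (orthoester carbon as a mixture) | CC[C@H](C)CC(=O)O[C@@H]1CC(C(=O)OC)=C[C@H]2OC(C)(OC)O[C@@H]12
F7 | step 3 | methyl 3-O-acetyl-5-O-[(3S)-3-methylpentanoyl]shikimate | CC[C@H](C)CC(=O)O[C@@H]1CC(C(=O)OC)=C[C@@H](OC(C)=O)[C@H]1O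
F8 | step 5 | methyl 2-diazo-2-[2-acetoxy-1-hydroxy-3-[(2R)-2-methylbutanoyloxy]-4-[(3S)-3-methylpentanoyloxy]cyclopentyl]acetate (ring centres as in 7, carbinol centre either way) | CC[C@H](C)CC(=O)O[C@@H]1CC(O)(C(=[N+]=[N-])C(=O)OC)[C@@H](OC(C)=O)[C@H]1OC(=O)[C@H](C)CC
F9 | step 6 | methyl 3-acetoxy-2-hydroxy-4-[(2R)-2-methylbutanoyloxy]-5-[(3S)-3-methylpentanoyloxy]cyclohexane-1-carboxylate (C3–C5 as in 9, C1/C2 mixture) | CC[C@H](C)CC(=O)O[C@@H]1CC(C(=O)OC)C(O)[C@@H](OC(C)=O)[C@H]1OC(=O)[C@H](C)CC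
F10 | step 6 | 2-O-methanesulfonate of F9 | CC[C@H](C)CC(=O)O[C@@H]1CC(C(=O)OC)C(OS(C)(=O)=O)[C@@H](OC(C)=O)[C@H]1OC(=O)[C@H](C)CC
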